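**Plan**
- Retrosynthesis first removes the eight O-methyl groups, then cuts two bonds of ring B: ketone-bearing carbon to fusion-bearing carbon, and oxygen-bearing carbon to the CH between the two oxygens. This opens ring B and the seven-membered ring together.
- The cut is possible because ring B is a pentasubstituted resorcinol. Its three adjacent carbon substituents (indane CH carrying the 3,5-dihydroxyphenyl group, ring-fusion CH, ketone carbon) and two meta oxygens map onto a cyclopenta-fused 4-methoxy-2-pyranone (C4a, C7a, C3–H, C4–OMe) plus a 3-methoxypropynoyl group tethered through ring A.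
- Further cuts: ynone to aldehyde to aryl vinyl group; pyranone to a cyclopentanone and malonyl dichloride; diarylmethine C–aryl and C3–aryl bonds (two conjugate additions); exocyclic C=C (aldol condensation); C4–aryl bond (addition to a 4-silyloxycyclopentenone).
- Forward: the five-membered ring is present from the start, the pyranone is annulated onto it, ring B and the cycloheptanone arise together in the cycloaddition, and demethylation ends the route.
- Stereochemistry: the first centre derives from purchased (S)-4-silyloxycyclopentenone; the other two ring centres follow from anti additions and equilibration to the all-trans ketone; the diarylmethine comes from face-selective addition to an E-arylidene ketone. The cycloaddition creates none.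
- The alkynyl ether is methyl rather than ethyl so that retro-ene loss of ethylene to a ketene cannot compete at the cycloaddition temperature; one reagent then removes all eight ethers.

Key step: step 13

Remark: the silyloxy enone, both aryl Grignard solutions, the bromo aldehyde, the vinylborate, malonyl dichloride and the chloro acetal are taken as purchasable; cyclopentanone positions are counted from the carbonyl carbon (C1) through the side-chain carbon (C2), and pyranones follow cyclopenta[b]pyran-2-one numbering.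

**Step 1**
Reactants: 1 2-bromo-4,6-dimethoxybenzaldehyde; 2 potassium vinyltrifluoroborate
Product: 3 2-ethenyl-4,6-dimethoxybenzaldehyde
Conditions: PdCl2(dppf) (3 mol %), Cs2CO3, THF–H2O 9:1, 80 °C
Reagents that add atoms: none
Why: Suzuki–Miyaura coupling of an aryl bromide with a vinyltrifluoroborate is routine and tolerates the ortho aldehyde; the vinyl group serves as a small, robust precursor of the later aldehyde.

**Step 2**
Reactants: 4 (4S)-4-[(tert-butyldimethylsilyl)oxy]cyclopent-2-en-1-one; 5 3,5-dimethoxyphenylmagnesium chloride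
Product: 6 (3R,4S)-4-[(tert-butyldimethylsilyl)oxy]-3-(3,5-dimethoxyphenyl)cyclopentan-1-one
Conditions: CuBr·SMe2 (10 mol %), THF, −78 °C; aq. NH4Cl at −78 °C
Reagents that add atoms: none
Why: Copper-catalysed conjugate addition of an aryl Grignard reagent to a 4-silyloxycyclopentenone occurs anti to the silyloxy group, so the purchased S centre sets the aryl-bearing carbon as R; the cold quench prevents enolate equilibration and loss of silanolate.

**Step 3**
Reactants: 6 (3R,4S)-4-[(tert-butyldimethylsilyl)oxy]-3-(3,5-dimethoxyphenyl)cyclopentan-1-one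
Product: 7 (3R,4S)-3-(3,5-dimethoxyphenyl)-4-hydroxycyclopentan-1-one
Conditions: HF·pyridine, THF, 0 °C to rt
Reagents that add atoms: none
Why: Fluoride-mediated desilylation under mildly acidic conditions frees the beta-hydroxy ketone without touching the aryl-bearing centre.

**Step 4**
Reactants: 7 (3R,4S)-3-(3,5-dimethoxyphenyl)-4-hydroxycyclopentan-1-one
Product: 8 (4S)-4-(3,5-dimethoxyphenyl)cyclopent-2-en-1-one
Conditions: MsCl, Et3N, CH2Cl2, −20 to 0 °C
Reagents that add atoms: none
Why: Mesylation of a beta-hydroxy ketone followed by E1cB elimination proceeds with triethylamine at low temperature, a base too weak and an exposure too short to remove the benzylic gamma-hydrogen of 8, so the S centre should be kept.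

**Step 5**
Reactants: 8 (4S)-4-(3,5-dimethoxyphenyl)cyclopent-2-en-1-one; 9 4-methoxyphenylmagnesium bromide; 3 2-ethenyl-4,6-dimethoxybenzaldehyde
Product: 11 (2R,3R,4S)-4-(3,5-dimethoxyphenyl)-2-[(2-ethenyl-4,6-dimethoxyphenyl)(hydroxy)methyl]-3-(4-methoxyphenyl)cyclopentan-1-one (both carbinol epimers), via bromomagnesium enolate 10 (not isolated)
Conditions: 9 added slowly to 8 and CuBr·SMe2 (10 mol %), THF, −78 °C; then 3, −78 °C; aq. NH4Cl
Reagents that add atoms: none
Why: In this tandem conjugate addition–aldol reaction (three-component coupling) the aryl group enters anti to the C4 aryl group (C3 becomes R) and the regiodefined enolate 10 adds to the aldehyde anti to the new C3 aryl group; the carbinol centre is left uncontrolled because the next step removes it.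

**Step 6**
Reactants: 11 (2R,3R,4S)-4-(3,5-dimethoxyphenyl)-2-[(2-ethenyl-4,6-dimethoxyphenyl)(hydroxy)methyl]-3-(4-methoxyphenyl)cyclopentan-1-one
Product: 12 (2E,3S,4S)-4-(3,5-dimethoxyphenyl)-2-[(2-ethenyl-4,6-dimethoxyphenyl)methylidene]-3-(4-methoxyphenyl)cyclopentan-1-one
Conditions: MsCl, Et3N, DMAP (cat.), CH2Cl2, 0 °C to rt
Reagents that add atoms: none
Why: Mesylation and E1cB elimination of the aldol (aldol condensation) should give the arylidene ketone as the E isomer, with ring A turned away from the carbonyl group, as is usual for 2-arylidene cyclopentanones.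

**Step 7**
Reactants: 12 (2E,3S,4S)-4-(3,5-dimethoxyphenyl)-2-[(2-ethenyl-4,6-dimethoxyphenyl)methylidene]-3-(4-methoxyphenyl)cyclopentan-1-one; 9 4-methoxyphenylmagnesium bromide
Product: 14 (2R,3R,4S)-4-(3,5-dimethoxyphenyl)-2-[(S)-(2-ethenyl-4,6-dimethoxyphenyl)(4-methoxyphenyl)methyl]-3-(4-methoxyphenyl)cyclopentan-1-one, via silyl enol ether 13 (not isolated)
Conditions: 9, CuBr·SMe2 (20 mol %), Me3SiCl, THF, −78 to −20 °C; then K2CO3, MeOH, rt
Reagents that add atoms: none
Why: In this Me3SiCl-accelerated copper-catalysed conjugate addition the C3 aryl group, pushed pseudoaxial by 1,3-allylic strain with ring A, should block one face of the E-arylidene so that the 4-methoxyphenyl group adds to the other face and sets the diarylmethine as R in 13; methanolysis of 13 under equilibrating conditions then places the side chain trans to the C3 aryl group (C2 = R).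

**Step 8**
Reactants: 14 (2R,3R,4S)-4-(3,5-dimethoxyphenyl)-2-[(S)-(2-ethenyl-4,6-dimethoxyphenyl)(4-methoxyphenyl)methyl]-3-(4-methoxyphenyl)cyclopentan-1-one; 15 malonyl dichloride
Product: 17 (5S,6R,7R)-5-(3,5-dimethoxyphenyl)-7-[(S)-(2-ethenyl-4,6-dimethoxyphenyl)(4-methoxyphenyl)methyl]-4-hydroxy-6-(4-methoxyphenyl)-6,7-dihydrocyclopenta[b]pyran-2(5H)-one, via kinetic silyl enol ether 16 (not isolated)
Conditions: LiN(iPr)2, Me3SiCl, THF, −78 °C; solvent exchange to Et2O; then 15, −78 °C to rt
Reagents that add atoms: none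
Why: Kinetic deprotonation at the unhindered C5 methylene gives silyl enol ether 16, which malonyl dichloride C-acylates and then O-acylates to close the 4-hydroxy-2-pyranone (known annulation of silyl enol ethers with malonyl dichloride), leaving the C2 centre untouched.

**Step 9**
Reactants: 17 (5S,6R,7R)-5-(3,5-dimethoxyphenyl)-7-[(S)-(2-ethenyl-4,6-dimethoxyphenyl)(4-methoxyphenyl)methyl]-4-hydroxy-6-(4-methoxyphenyl)-6,7-dihydrocyclopenta[b]pyran-2(5H)-one
Product: 18 (5S,6R,7R)-5-(3,5-dimethoxyphenyl)-7-[(S)-(2-ethenyl-4,6-dimethoxyphenyl)(4-methoxyphenyl)methyl]-4-methoxy-6-(4-methoxyphenyl)-6,7-dihydrocyclopenta[b]pyran-2(5H)-one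
Conditions: Me2SO4, K2CO3, acetone, rt
Reagents that add atoms: dimethyl sulfate COS(=O)(=O)OC
Why: O-Alkylation of the acidic 4-hydroxy-2-pyranone with dimethyl sulfate and carbonate gives the 4-methoxy-2-pyranone, and the mild heterogeneous base should not remove the hydrogen at C7.

**Step 10**
Reactants: 18 (5S,6R,7R)-5-(3,5-dimethoxyphenyl)-7-[(S)-(2-ethenyl-4,6-dimethoxyphenyl)(4-methoxyphenyl)methyl]-4-methoxy-6-(4-methoxyphenyl)-6,7-dihydrocyclopenta[b]pyran-2(5H)-one
Product: 19 (5S,6R,7R)-5-(3,5-dimethoxyphenyl)-7-[(S)-(2-formyl-4,6-dimethoxyphenyl)(4-methoxyphenyl)methyl]-4-methoxy-6-(4-methoxyphenyl)-6,7-dihydrocyclopenta[b]pyran-2(5H)-one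
Conditions: OsO4 (2 mol %), NaIO4, 2,6-lutidine, dioxane–H2O 3:1, rt
Reagents that add atoms: osmium tetroxide O=[Os](=O)(=O)=O; sodium periodate [Na+].[O-]I(=O)(=O)=O
Why: In this Lemieux–Johnson cleavage OsO4 should dihydroxylate the monosubstituted styrene far faster than the tri- and tetrasubstituted pyranone double bonds, and periodate cleaves the diol to the aldehyde.

**Step 11**
Reactants: 19 (5S,6R,7R)-5-(3,5-dimethoxyphenyl)-7-[(S)-(2-formyl-4,6-dimethoxyphenyl)(4-methoxyphenyl)methyl]-4-methoxy-6-(4-methoxyphenyl)-6,7-dihydrocyclopenta[b]pyran-2(5H)-one; 20 chloroacetaldehyde dimethyl acetal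
Product: 21 (5S,6R,7R)-5-(3,5-dimethoxyphenyl)-7-[(S)-[2-(1-hydroxy-3-methoxyprop-2-yn-1-yl)-4,6-dimethoxyphenyl](4-methoxyphenyl)methyl]-4-methoxy-6-(4-methoxyphenyl)-6,7-dihydrocyclopenta[b]pyran-2(5H)-one (both carbinol epimers)
Conditions: 20 and LiNEt2 (from Et2NH and n-BuLi, 2.9 equiv per 20), THF, 0 °C; then 19, −78 °C; AcOH quench at −78 °C
Reagents that add atoms: none
Why: Lithium methoxyacetylide, formed by double elimination from the chloro acetal, should add to the aryl aldehyde at −78 °C much faster than it attacks or deprotonates the pyranone (acetylide 1,2-addition); the carbinol centre is irrelevant because it is oxidised next.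

**Step 12**
Reactants: 21 (5S,6R,7R)-5-(3,5-dimethoxyphenyl)-7-[(S)-[2-(1-hydroxy-3-methoxyprop-2-yn-1-yl)-4,6-dimethoxyphenyl](4-methoxyphenyl)methyl]-4-methoxy-6-(4-methoxyphenyl)-6,7-dihydrocyclopenta[b]pyran-2(5H)-one
Product: 22 (5S,6R,7R)-7-[(S)-[2,4-dimethoxy-6-(3-methoxyprop-2-ynoyl)phenyl](4-methoxyphenyl)methyl]-5-(3,5-dimethoxyphenyl)-4-methoxy-6-(4-methoxyphenyl)-6,7-dihydrocyclopenta[b]pyran-2(5H)-one
Conditions: MnO2 (activated, excess), CH2Cl2, rt
Reagents that add atoms: none
Why: MnO2 oxidises the benzylic, propargylic alcohol to the ynone under neutral anhydrous conditions that should spare the ynol ether and the C7 centre.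

**Step 13**
Reactants: 22 (5S,6R,7R)-7-[(S)-[2,4-dimethoxy-6-(3-methoxyprop-2-ynoyl)phenyl](4-methoxyphenyl)methyl]-5-(3,5-dimethoxyphenyl)-4-methoxy-6-(4-methoxyphenyl)-6,7-dihydrocyclopenta[b]pyran-2(5H)-one
Product: 24 octamethyl ether of 25 (tetracyclic ketone; ring A and ring B each carry two methoxy groups; configurations as in 25), via bridged lactone 23 (not isolated)
Conditions: PhMe (degassed, 0.005 M), BHT (5 mol %), sealed tube, 130 °C
Reagents that add atoms: none
Why: On heating, the 2-pyranone diene (C3 to C7a) and the tethered ynone should undergo a normal-demand intramolecular Diels–Alder reaction to bridged lactone 23, which loses carbon dioxide by cycloreversion to give the arene; the closest known reaction type is the intramolecular 2-pyranone–alkyne cycloaddition with extrusion of carbon dioxide. Ring B is closed by the (4+2) cycloaddition itself, through the bonds from the ynone alpha-carbon to C7a and from the methoxy-bearing beta-carbon to C3, and becomes aromatic in the retro-(4+2) step. The seven-membered ring closes in the same event as the tether ring of the cycloaddition, through the alpha-carbon–C7a bond, with the alpha-carbon inside the new ring. No stereocentre is created in 24: the two bridgeheads of 23 are fixed by the tether, which leaves C7 on one face of the pyranone, and they vanish on aromatisation. The step needs regiocontrol, which the tether enforces and polarity reinforces (nucleophilic pyranone C3 to the electrophilic alkoxy-bearing carbon), and it needs retention at C7 and at the diarylmethine, which neutral base-free conditions should secure. The methyl ynol ether has no hydrogen placed for retro-ene loss of an alkene, so the dienophile should survive the temperature required.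

**Step 14**
Reactants: 24 octamethyl ether of 25
Product: 25 CNP0116600.1 (seven-ring methine bearing 4-hydroxyphenyl S; ring-fusion CH R; five-ring CH bearing 4-hydroxyphenyl S; five-ring CH bearing 3,5-dihydroxyphenyl S)
Conditions: BBr3 (excess), CH2Cl2, −78 °C to rt; then MeOH, H2O
Reagents that add atoms: none
Why: Boron tribromide cleaves all eight aryl methyl ethers (Lewis-acid ether cleavage) and should leave the diaryl ketone and the four methine centres, none of which is epimerisable under acid, unchanged.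

**Compound list**
1 | 2-bromo-4,6-dimethoxybenzaldehyde | O=Cc1c(Br)cc(OC)cc1OC | starting material
2 | potassium vinyltrifluoroborate | [K+].C=C[B-](F)(F)F | starting material
3 | 2-ethenyl-4,6-dimethoxybenzaldehyde | O=Cc1c(C=C)cc(OC)cc1OC | intermediate
4 | (4S)-4-[(tert-butyldimethylsilyl)oxy]cyclopent-2-en-1-one | O=C1C=C[C@@H](O[Si](C)(C)C(C)(C)C)C1 | starting material
5 | 3,5-dimethoxyphenylmagnesium chloride (THF solution) | COc1cc(OC)cc([Mg]Cl)c1 | starting material
6 | (3R,4S)-4-[(tert-butyldimethylsilyl)oxy]-3-(3,5-dimethoxyphenyl)cyclopentan-1-one | O=C1C[C@H](c2cc(OC)cc(OC)c2)[C@@H](O[Si](C)(C)C(C)(C)C)C1 | intermediate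
7 | (3R,4S)-3-(3,5-dimethoxyphenyl)-4-hydroxycyclopentan-1-one | O=C1C[C@H](c2cc(OC)cc(OC)c2)[C@@H](O)C1 | intermediate
8 | (4S)-4-(3,5-dimethoxyphenyl)cyclopent-2-en-1-one | O=C1C=C[C@@H](c2cc(OC)cc(OC)c2)C1 | intermediate
9 | 4-methoxyphenylmagnesium bromide (THF solution) | COc1ccc([Mg]Br)cc1 | starting material
10 | bromomagnesium (3R,4S)-4-(3,5-dimethoxyphenyl)-3-(4-methoxyphenyl)cyclopent-1-en-1-olate | Br[Mg]OC1=C[C@H](c2ccc(OC)cc2)[C@@H](c2cc(OC)cc(OC)c2)C1 | intermediate (not isolated)
11 | (2R,3R,4S)-4-(3,5-dimethoxyphenyl)-2-[(2-ethenyl-4,6-dimethoxyphenyl)(hydroxy)methyl]-3-(4-methoxyphenyl)cyclopentan-1-one, both carbinol epimers | O=C1[C@@H](C(O)c2c(C=C)cc(OC)cc2OC)[C@H](c2ccc(OC)cc2)[C@@H](c2cc(OC)cc(OC)c2)C1 | intermediate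
12 | (2E,3S,4S)-4-(3,5-dimethoxyphenyl)-2-[(2-ethenyl-4,6-dimethoxyphenyl)methylidene]-3-(4-methoxyphenyl)cyclopentan-1-one | O=C1/C(=C/c2c(C=C)cc(OC)cc2OC)[C@H](c2ccc(OC)cc2)[C@@H](c2cc(OC)cc(OC)c2)C1 | intermediate
13 | C1=C2 trimethylsilyl enol ether of 14 (1-trimethylsilyloxycyclopentene carrying the R-configured diarylmethyl group at C2, 4-methoxyphenyl at C3 and 3,5-dimethoxyphenyl at C4, 3,4-trans) | C[Si](C)(C)OC1=C([C@@H](c2ccc(OC)cc2)c2c(C=C)cc(OC)cc2OC)[C@H](c2ccc(OC)cc2)[C@@H](c2cc(OC)cc(OC)c2)C1 | intermediate (not isolated)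
14 | (2R,3R,4S)-4-(3,5-dimethoxyphenyl)-2-[(S)-(2-ethenyl-4,6-dimethoxyphenyl)(4-methoxyphenyl)methyl]-3-(4-methoxyphenyl)cyclopentan-1-one | O=C1[C@@H]([C@@H](c2ccc(OC)cc2)c2c(C=C)cc(OC)cc2OC)[C@H](c2ccc(OC)cc2)[C@@H](c2cc(OC)cc(OC)c2)C1 | intermediate
15 | malonyl dichloride | ClC(=O)CC(Cl)=O | starting material
16 | kinetic C1=C5 trimethylsilyl enol ether of 14 (all three ring substituents mutually trans) | C[Si](C)(C)OC1=C[C@H](c2cc(OC)cc(OC)c2)[C@@H](c2ccc(OC)cc2)[C@@H]1[C@@H](c2ccc(OC)cc2)c2c(C=C)cc(OC)cc2OC | intermediate (not isolated)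
17 | (5S,6R,7R)-5-(3,5-dimethoxyphenyl)-7-[(S)-(2-ethenyl-4,6-dimethoxyphenyl)(4-methoxyphenyl)methyl]-4-hydroxy-6-(4-methoxyphenyl)-6,7-dihydrocyclopenta[b]pyran-2(5H)-one | O=C1C=C(O)C2=C(O1)[C@@H]([C@@H](c3ccc(OC)cc3)c3c(C=C)cc(OC)cc3OC)[C@H](c3ccc(OC)cc3)[C@H]2c2cc(OC)cc(OC)c2 | intermediate
18 | 4-methoxy analogue of 17 (4-O-methyl ether) | O=C1C=C(OC)C2=C(O1)[C@@H]([C@@H](c3ccc(OC)cc3)c3c(C=C)cc(OC)cc3OC)[C@H](c3ccc(OC)cc3)[C@H]2c2cc(OC)cc(OC)c2 | intermediate
19 | (5S,6R,7R)-5-(3,5-dimethoxyphenyl)-7-[(S)-(2-formyl-4,6-dimethoxyphenyl)(4-methoxyphenyl)methyl]-4-methoxy-6-(4-methoxyphenyl)-6,7-dihydrocyclopenta[b]pyran-2(5H)-one | O=C1C=C(OC)C2=C(O1)[C@@H]([C@@H](c3ccc(OC)cc3)c3c(C=O)cc(OC)cc3OC)[C@H](c3ccc(OC)cc3)[C@H]2c2cc(OC)cc(OC)c2 | intermediate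
20 | chloroacetaldehyde dimethyl acetal (2-chloro-1,1-dimethoxyethane) | COC(CCl)OC | starting material
21 | propargylic alcohol: 19 with the formyl group replaced by 1-hydroxy-3-methoxyprop-2-yn-1-yl, both carbinol epimers | O=C1C=C(OC)C2=C(O1)[C@@H]([C@@H](c3ccc(OC)cc3)c3c(C(O)C#COC)cc(OC)cc3OC)[C@H](c3ccc(OC)cc3)[C@H]2c2cc(OC)cc(OC)c2 | intermediate
22 | (5S,6R,7R)-7-[(S)-[2,4-dimethoxy-6-(3-methoxyprop-2-ynoyl)phenyl](4-methoxyphenyl)methyl]-5-(3,5-dimethoxyphenyl)-4-methoxy-6-(4-methoxyphenyl)-6,7-dihydrocyclopenta[b]pyran-2(5H)-one | O=C1C=C(OC)C2=C(O1)[C@@H]([C@@H](c3ccc(OC)cc3)c3c(C(=O)C#COC)cc(OC)cc3OC)[C@H](c3ccc(OC)cc3)[C@H]2c2cc(OC)cc(OC)c2 | intermediate (precursor of the key step)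
23 | bridged lactone (2-oxabicyclo[2.2.2]octadienone) formed by addition of the ynone across pyranone C3 and C7a on the face of the tether | O=C1O[C@@]23C4=C(OC)[C@@H]1C(OC)=C2[C@H](c5cc(OC)cc(OC)c5)[C@@H](c5ccc(OC)cc5)[C@@H]3[C@@H](c5ccc(OC)cc5)c5c(OC)cc(OC)cc5C4=O | intermediate (not isolated)
24 | octamethyl ether of 25 | O=C1c2cc(OC)cc(OC)c2[C@H](c2ccc(OC)cc2)[C@@H]2c3c1c(OC)cc(OC)c3[C@H](c1cc(OC)cc(OC)c1)[C@H]2c1ccc(OC)cc1 | intermediate (product of the key step)
25 | CNP0116600.1 | O=C1c2cc(O)cc(O)c2[C@H](c2ccc(O)cc2)[C@@H]2c3c1c(O)cc(O)c3[C@H](c1cc(O)cc(O)c1)[C@H]2c1ccc(O)cc1 | target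

**Totals and risks**
Total step count: 14. Longest linear sequence: 13 steps (4 to 25, steps 2–14); step 1 is the only side branch.

Most likely to fail:

Step 13. The tether has to fold into a benzo-fused seven-membered ring next to a fully substituted cyclopentane, so the cycloaddition may be slower than thermal decomposition of the alkoxy ynone. The fallback reverses the order of ring formation; it sets out from 8 and comes back at 24.
- Copper-catalysed addition of 9 to 8 with trapping by 4-methoxybenzaldehyde gives the aldol (2R,3R,4S)-4-(3,5-dimethoxyphenyl)-2-[hydroxy(4-methoxyphenyl)methyl]-3-(4-methoxyphenyl)cyclopentan-1-one F1, which tert-butyldimethylsilyl triflate and 2,6-lutidine convert into the silyl ether F2.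
- Kinetic enolisation with LiN(iPr)2 and Me3SiCl gives the trimethylsilyl enol ether F3; 15 turns it into the hydroxypyranone F4, and dimethyl sulfate with K2CO3 gives the methoxypyranone F5.
- Separately, lithium methoxyacetylide and 3,5-dimethoxybenzaldehyde give the propargylic alcohol F6, which MnO2 oxidises to the ynone F7.
- Heating F5 with F7 should give, by the same polarity-matched orientation, the bridged lactone F8 and, after loss of carbon dioxide, the benzophenone F9, in which ring B is complete.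
- BF3·OEt2 in CH2Cl2 then ionises the benzylic silyl ether, and Friedel–Crafts alkylation of ring A at the position ortho to the ketone and para to a methoxy group closes the seven-membered ring to 24. This closure is expected to place the 4-methoxyphenyl group trans to the neighbouring ring bond, as in 24.

Step 7. Addition to an arylidene carrying two ortho substituents may be slow, and erosion of the alkene geometry or poor facial discrimination would scramble the diarylmethine centre. The fallback forms the other aryl–carbon bond of that centre; it sets out from 8 and comes back at 14.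
- The aldol F1, made from 8, 9 and 4-methoxybenzaldehyde as above, is ionised with HBF4·OEt2 in CH2Cl2 at −78 °C in the presence of excess 1-bromo-3,5-dimethoxybenzene.
- The benzylic cation, with the C2 hydrogen in its plane to minimise 1,3-allylic strain, should be attacked by the arene on the face turned away from C3 and the C4 aryl group. Reaction at the arene position ortho to bromine and para to a methoxy group gives the bromo ketone (2R,3R,4S)-2-[(S)-(2-bromo-4,6-dimethoxyphenyl)(4-methoxyphenyl)methyl]-4-(3,5-dimethoxyphenyl)-3-(4-methoxyphenyl)cyclopentan-1-one F10 (diastereoselective Friedel–Crafts alkylation).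
- Suzuki–Miyaura coupling of F10 with 2 under the conditions of step 1 gives 14.

Step 8. Incomplete regiocontrol in the enolisation, competing O-acylation, or acid-promoted side reactions in the one-flask annulation may erode the pyranone. The fallback builds the ring in stages; it sets out from 14 and comes back at 17.
- The kinetic lithium enolate of 14 (LiN(iPr)2, THF, −78 °C) is C-acylated with N-methoxy-N-methylacetamide to the 5-acetyl ketone F11.
- Dianion formation (LiN(iPr)2, 2.2 equiv) and carboxylation at the methyl terminus with CO2 gives the 3,5-dioxo acid F12.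
- Trifluoroacetic anhydride in CH2Cl2 closes the enol lactone to 17.

**Further compounds**
F1 | step 13 | (2R,3R,4S)-4-(3,5-dimethoxyphenyl)-2-[hydroxy(4-methoxyphenyl)methyl]-3-(4-methoxyphenyl)cyclopentan-1-one (both carbinol epimers) | O=C1[C@@H](C(O)c2ccc(OC)cc2)[C@H](c2ccc(OC)cc2)[C@@H](c2cc(OC)cc(OC)c2)C1
F2 | step 13 | tert-butyldimethylsilyl ether of F1 | O=C1[C@@H](C(O[Si](C)(C)C(C)(C)C)c2ccc(OC)cc2)[C@H](c2ccc(OC)cc2)[C@@H](c2cc(OC)cc(OC)c2)C1
F3 | step 13 | kinetic C1=C5 trimethylsilyl enol ether of F2 | C[Si](C)(C)OC1=C[C@H](c2cc(OC)cc(OC)c2)[C@@H](c2ccc(OC)cc2)[C@@H]1C(O[Si](C)(C)C(C)(C)C)c1ccc(OC)cc1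
F4 | step 13 | (5S,6R,7R)-7-[(tert-butyldimethylsilyloxy)(4-methoxyphenyl)methyl]-5-(3,5-dimethoxyphenyl)-4-hydroxy-6-(4-methoxyphenyl)-6,7-dihydrocyclopenta[b]pyran-2(5H)-one | O=C1C=C(O)C2=C(O1)[C@@H](C(O[Si](C)(C)C(C)(C)C)c3ccc(OC)cc3)[C@H](c3ccc(OC)cc3)[C@H]2c2cc(OC)cc(OC)c2
F5 | step 13 | 4-O-methyl ether of F4 | O=C1C=C(OC)C2=C(O1)[C@@H](C(O[Si](C)(C)C(C)(C)C)c3ccc(OC)cc3)[C@H](c3ccc(OC)cc3)[C@H]2c2cc(OC)cc(OC)c2
F6 | step 13 | 1-(3,5-dimethoxyphenyl)-3-methoxyprop-2-yn-1-ol (racemic) | COC#CC(O)c1cc(OC)cc(OC)c1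
F7 | step 13 | 1-(3,5-dimethoxyphenyl)-3-methoxyprop-2-yn-1-one | COC#CC(=O)c1cc(OC)cc(OC)c1
F8 | step 13 | bridged lactone from F5 and F7 (bridgehead configuration not defined) | O=C1OC23C(C(=O)c4cc(OC)cc(OC)c4)=C(OC)C1C(OC)=C2[C@H](c4cc(OC)cc(OC)c4)[C@@H](c4ccc(OC)cc4)[C@@H]3C(O[Si](C)(C)C(C)(C)C)c4ccc(OC)cc4
F9 | step 13 | indane benzophenone with ring B complete: 3,5-dimethoxybenzoyl group on ring B, silyloxy(4-methoxyphenyl)methyl group on the future ring-fusion carbon, all-trans indane | COc1cc(OC)cc(c1)C(=O)c1c(OC)cc(OC)c2c1[C@@H](C(O[Si](C)(C)C(C)(C)C)c1ccc(OC)cc1)[C@H](c1ccc(OC)cc1)[C@H]2c1cc(OC)cc(OC)c1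
F10 | step 7 | (2R,3R,4S)-2-[(S)-(2-bromo-4,6-dimethoxyphenyl)(4-methoxyphenyl)methyl]-4-(3,5-dimethoxyphenyl)-3-(4-methoxyphenyl)cyclopentan-1-one | O=C1[C@@H]([C@@H](c2ccc(OC)cc2)c2c(Br)cc(OC)cc2OC)[C@H](c2ccc(OC)cc2)[C@@H](c2cc(OC)cc(OC)c2)C1
F11 | step 8 | 5-acetyl derivative of 14 (keto–enol mixture at C5) | O=C1C(C(C)=O)[C@H](c2cc(OC)cc(OC)c2)[C@@H](c2ccc(OC)cc2)[C@@H]1[C@@H](c2ccc(OC)cc2)c2c(C=C)cc(OC)cc2OC
F12 | step 8 | 3-oxo-3-(2-oxocyclopentyl)propanoic acid derived from F11 by carboxylation of the acetyl methyl group | O=C1C(C(=O)CC(=O)O)[C@H](c2cc(OC)cc(OC)c2)[C@@H](c2ccc(OC)cc2)[C@@H]1[C@@H](c2ccc(OC)cc2)c2c(C=C)cc(OC)cc2OC
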